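You may have met a neighbour of alpha charged with 0.20 M of starting material instead of 0.50 M. Its question is the same as in these three flasks: how much activated form closes to ring before starting material catches it?

common to all: starting material 0.50 M; gas 24 mM (held); time 80 min

| charge | temperature |
|---|---|
| zeta | −25 °C |
| eta | −10 °C |
| alpha | 5 °C |

- percent here means starting material units held: one open dimer counts as two
- at the start none of activator is dissolved
- the constants hold at 5 °C; other temperatures follow from the activation energies and enthalpies

* the flask with the highest amount of ring, in percent of the starting material charged ("all alike" if they lie within 1.5 percentage points) (zeta / eta / alpha / all alike)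
* final ring, as a percentage of the starting material charged, in zeta
* final ring, as a percentage of the starting material charged, in eta
* final ring, as a percentage of the starting material charged, in alpha

Activated form has two exits. It closes to ring with 0.105 min⁻¹ at 5 °C, or it meets starting material and gives open dimer, which costs two units of starting material. Gas feeds activator with 13.2 min⁻¹, faster than starting material takes it up at the start, so activator stays near saturation and activation is pseudo-first-order, with 0.105 min⁻¹ in alpha.

My measure is the dimer pull m, a selectivity factor: the dimer constant times the charge of starting material, doubled, over the closure constant. In alpha, m is 7.86. If activated form is used as fast as it is made, integrating over the charge gives a share ln(1+m)/m passing through ring, here 27.8 %. The ring and its isomer relax towards each other with a half-life of 1.30 min in alpha, far shorter than 80 min, so dividing by 1 plus 1.73 leaves 10.2 % ring in alpha.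

But is that assumption sound? In alpha, the activation constant about equals the closure constant, so activated form lags behind starting material, and whatever outlasts starting material can still close. I therefore expect alpha somewhat above my figure.

Now go to logarithms. From alpha down to zeta, closure slows by a factor of 105 and dimer formation by a factor of 10, since the dimer step's activation energy is lower by 45.0 kJ mol⁻¹. So log10 m rises by 1.02. The same formula is poor in zeta, where activation outruns closure by a factor of 15.2. A time ceiling serves better: even a charge standing wholly as activated form from the first minute could pass 7.70 % to ring in zeta, less than my alpha figure. For eta my reckoning stops here.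

The forecast names alpha, with 1.3 % in zeta, 4.1 % in eta and 13.3 % in alpha. Of zeta it says: “Much activated form remains unconverted”.

    starting material + activator → activated form (k1 = 4.38 L mol⁻¹ min⁻¹, Ea1 = 37.0 kJ mol⁻¹)
    activated form → ring (k2 = 0.105 min⁻¹, Ea2 = 89.0 kJ mol⁻¹)
    starting material + activated form → open dimer (k3 = 0.825 L mol⁻¹ min⁻¹, Ea3 = 44.0 kJ mol⁻¹)
    ring ⇌ isomer of the product (K4 = 1.73, k4 = 0.338 min⁻¹, Ea4 = 72.0 kJ mol⁻¹, ΔH4 = −72.0 kJ mol⁻¹)
    activator → decomposition product (k5 = 4.96 × 10⁻⁴ min⁻¹, Ea5 = 97.0 kJ mol⁻¹)
    gas ⇌ activator, rate k6*(csat - [activator]) (k6 = 13.2 min⁻¹, csat = 24 mM)
    (constants at 5 °C)

The simulation gives alpha, with 1.33 % in zeta, 4.17 % in eta and 13.3 % in alpha, so the forecast holds. Alpha's ring does not move when left ten times as long. Ring and isomer together in alpha read 36.4 %, above my 27.8 %, on the side I expected.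

For the neighbour at 0.20 M, m falls to 3.14 and the share rises to 45.2 %. Scaling alpha's ring by that change gives 21.6 %. The simulation gives 21.2 %.

All constants stand for no real mixture; the run is a simulation.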